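Begin with the constants these runs can give, after setting out the flasks.

| flask | X | temperature | remark | time |
|---|---|---|---|---|
| theta | 14 mM | 5 °C | run made earlier |  |
| beta | 22 mM | 35 °C | run made earlier |  |
| north | 29 mM | 10 °C |  | 6.0 d |
| east | 29 mM |  | at 10 °C until 4.0 d, from then on at 60 °C | 6.0 d |
| west | 29 mM | 35 °C |  | 6.0 d |
| south-east | 29 mM | 60 °C |  | 6.0 d |

theta run (percent of the X charged)

| time / d | G / % | X / % |
|---|---|---|
| 0.250 | 1.2 | 100.1 |
| 0.417 | 0.1 | 99.8 |
| 0.625 | 1.6 | 98.8 |
| 1.04 | 1.2 | 98.8 |
| 1.67 | 3.2 | 98.3 |
| 2.50 | 2.7 | 97.2 |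
| 4.00 | 4.3 | 95.2 |

beta run (percent of the X charged)

| time / h | G / % | X / % |
|---|---|---|
| 2.00 | 8.5 | 92.2 |
| 3.00 | 9.3 | 88.9 |
| 4.00 | 13.4 | 87.1 |
| 8.00 | 22.3 | 75.5 |
| 12.0 | 32.0 | 66.2 |
| 20.0 | 46.1 | 48.3 |
| 30.0 | 60.7 | 33.4 |

(each reading ± 1 percentage point)

- a reading or a percentage of G counts all its forms, free or not

1. the flask with the highest amount of G, in percent of the X charged ("all alike" if they lie within 1.5 percentage points) (north / east / west / south-east / all alike)
2. final G, as a percentage of the X charged, in north
3. final G, as a percentage of the X charged, in east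
4. final G, as a percentage of the X charged, in west
5. final G, as a percentage of the X charged, in south-east

First ask whether X is used up in west, which has the temperature of the beta run. The X left at the last beta reading gives a first-order constant of 0.877 d⁻¹. Over 6.0 d that makes 5.26 lifetimes, so by this reckoning west keeps 0.518% of its X.

Next ask where the reacted X goes. In the beta run, the gap between the charge and X plus G reads 5.60% at 20.0 h and 5.90% at 30.0 h, while G climbs from 46.1% to 60.7%. Each reading is good to 1 percentage point, so these two gaps cannot show whether the gap follows G. Take as a working quantity the missing amount, the part of the charge found neither as X nor as G, counted in mM and not in percent: 1.30 mM.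

Then ask what this costs west. Suppose the amount holds at one temperature. Its share in west is then 4.48%, smaller than in the beta run, and my reckoning puts G in west at 95.0%. No earlier run stands at 60 °C, so leave the hot flasks open.

The forecast differs: north 14%, east 28%, west 65%, south-east 22%, with most in west: “West is the safest pick, with wide ranges”.

The flasks give north 15.3%, east 76.0%, west 94.8% and south-east 75.8%, with most in west.

    X → G (k = 0.0349 h⁻¹, Ea = 98.0 kJ mol⁻¹)
    G ⇌ J (K = 2.00, k = 0.115 h⁻¹, Ea = 96.0 kJ mol⁻¹, ΔH = 60.0 kJ mol⁻¹)
    D ⇌ G, rate k3*(cs3 - [G]) while solid is left; crystals form when [G] > cs3 (solubility = 0.570 mM, k = 14.8 h⁻¹)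
    X → Q (k = 2.05 × 10⁻⁴ h⁻¹, Ea = 128 kJ mol⁻¹)
    (constants at 35 °C)

West lacks 1.31 mM beyond its remaining X, beside 1.30 mM read from the smaller beta charge. In south-east, part of the reason for its 75.8% of G is the falling back of J to G together with the limit of solubility of G: the same run without the falling back ends at 0%, and without the limit at 7.83%. North is low for another reason, mainly the time given: left until 60.0 d, north reads 81.4%.

Now take the neighbour flask that is east with 73 mM of X. East's missing amount is 6.97 mM, or 5.36 times 1.30 mM, and held fixed it gives G of 90.5%. The computed flask gives 89.7%.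

All runs are simulated for substances that don't exist, and the scatter is random.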